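I have to decide whether the winter flask earns its coupling partner: 5.00 times the charge of substrate, the limiting reagent, where the dawn run took 2.50 times and the noon run 3.75 times.

in all of them: substrate 0.200 M; catalyst 0.0200 M

|  | coupling partner | time |
|---|---|---|
| dawn | 0.500 M |  |
| noon | 0.750 M |  |
| winter | 1.00 M | 23 min |

| run | time / min | [product] / M |
|---|---|---|
| dawn run | 0.92 | 0.0081 |
| dawn run | 1.8 | 0.0159 |
| dawn run | 3.3 | 0.0297 |
| dawn run | 6.3 | 0.0520 |
| dawn run | 12 | 0.0888 |
| dawn run | 23 | 0.1414 |
| noon run | 0.92 | 0.0084 |
| noon run | 1.8 | 0.0164 |
| noon run | 3.3 | 0.0297 |
| noon run | 6.3 | 0.0525 |
| noon run | 12 | 0.0910 |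
| noon run | 23 | 0.1430 |

(standard deviation of a reading: 6 × 10⁻⁴ M)

1. the exponent of [coupling partner] in the starting rate at the charge of the dawn run (at the point where two percent of the substrate have become product)
2. product in the winter run at 23 min, as a share of the substrate charged

- Overall: substrate + coupling partner -> product, with catalyst as catalyst.
- Constant volume, constant temperature.
- Bound and free are read together.
- An order is taken over about fifteen percent of the charge, up and down.

The dawn and noon runs look nearly the same. By 23 min the dawn run has turned 70.7% of the charge and the noon run 71.5%. Earlier they read close too: at 12 min the dawn run stands at 44.4% of the charge and the noon run at 45.5%, a gap of 1.1 percentage points.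

So I treat the extra partner as a small correction and reckon nothing else. My measure is the end clock, the logarithm of one over the fraction of substrate still unturned, divided by the time: 0.0534 min⁻¹ for the dawn run and 0.0546 min⁻¹ for the noon run. Between these two charges the clock climbs with the partner charge to a mean exponent of 0.0550. That is a rough reading, since the gap of 0.8 points stands against a scatter of 0.300% of the charge on each reading. Carried from the noon run to the winter charge, it multiplies the clock by 1.02, which gives me 72.1%.

The forecast gives 72% for the winter run and 0.06 for the exponent at the dawn charge, saying “That points to near-saturation in partner”. Its exponent is a local one from a hyperbola, and mine is a mean over the two charges.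

The flask gives 71.7% and an exponent of 0.11.

    catalyst + substrate ⇌ catalyst-substrate complex, settled at all times (2.860 M⁻¹)
    catalyst + coupling partner ⇌ catalyst-reagent complex, settled at all times (10.90 M⁻¹)
    catalyst-substrate complex + catalyst-reagent complex → product + 2 catalyst (259.2 M⁻¹ min⁻¹)
    2 coupling partner ⇌ idle reagent dimer, settled at all times (20.10 M⁻¹)

The winter clock is 0.0548 min⁻¹, which is 1.00 times the noon clock. In the simulated winter run with the binding of two coupling partner into idle reagent dimer taken away, product reaches 39.9% at the asked time, a clock of 0.0221 min⁻¹, or 0.405 of the noon clock. The dimer holds the winter share up, and it lifts the exponent at the dawn charge from −0.55 to 0.11.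

(The earlier runs and the new flask come from a simulation on assumed constants.)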